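**Assumptions.** The target has no stereocentre, stereogenic axis or double-bond isomerism, so there is no enantiomer to control; it is made as drawn. 9‑BBN and trifluoroacetic anhydride are numbered as reactants because their atoms sit in non‑isolated intermediates.

**Retrosynthetic overview**
1. Last bond cut: the ring C–O bond ortho to the acetyl group, traced back to an aryl C–H; forward, a ketone‑directed Pd C–H oxygenation run on the free para‑phenol ketone (key step, new).
2. Aryl–CH2 bond ortho to the acetyl group: B‑alkyl Suzuki–Miyaura coupling of a terminal‑alkene/9‑BBN adduct with ring‑brominated 4′‑hydroxyacetophenone.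
3. Phenyl–CH2 bond at the far chain end: Cu‑catalysed coupling of phenylmagnesium bromide with 10‑bromodec‑1‑ene.
4. No ring is formed; both benzene rings are bought, and the para oxygen arrives with the bromoketone.

**Step 1**
Reactants: 1 10‑bromodec‑1‑ene; 2 phenylmagnesium bromide (1.0 M in THF, 1.3 equiv)
Product: 3 dec‑9‑en‑1‑ylbenzene
Conditions: Li2CuCl4 (3 mol%), THF, −10 °C → rt; aq NH4Cl
Reagents that add atoms: none
Why: Cu‑catalysed Grignard/primary alkyl bromide cross‑coupling (Kochi type, cuprate displacement of bromide) is clean for unhindered primary bromides and leaves the remote terminal alkene untouched; no stereocentre is formed.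

**Step 2**
Reactants: 3 dec‑9‑en‑1‑ylbenzene (1.3 equiv); 4 9‑borabicyclo[3.3.1]nonane (9‑BBN, 0.5 M in THF, 1.25 equiv); 5 1‑(2‑bromo‑4‑hydroxyphenyl)ethan‑1‑one (ring bromide, 1.0 equiv)
Product: 7 1‑[4‑hydroxy‑2‑(10‑phenyldecyl)phenyl]ethan‑1‑one, via 9‑(10‑phenyldecyl)‑9‑BBN 6 (not isolated)
Conditions: (i) 3 + 4, THF, 0 °C → rt; (ii) 5, PdCl2(dppf)·CH2Cl2 (3 mol%), 3 M aq K3PO4 (4 equiv), THF/DMF, 60 °C; aq NH4Cl
Reagents that add atoms: none
Why: 9‑BBN hydroborates the terminal alkene anti‑Markovnikov, and the B‑alkyl‑9‑BBN then undergoes B‑alkyl Suzuki–Miyaura coupling with the ortho‑acyl‑activated aryl bromide; all B–H is consumed before the ketone is added, the phenol is carried as its phenoxide, and no stereocentre is formed.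

**Step 3**
Reactants: 7 1‑[4‑hydroxy‑2‑(10‑phenyldecyl)phenyl]ethan‑1‑one; 8 trifluoroacetic anhydride
Product: 11 1‑[2,4‑dihydroxy‑6‑(10‑phenyldecyl)phenyl]ethan‑1‑one (the target), via aryl mono(trifluoroacetate) 9 (not isolated), via aryl bis(trifluoroacetate) 10 (not isolated)
Conditions: (i) TFAA/TFA (1:9), rt, 30 min; (ii) Pd(OAc)2 (10 mol%), PhI(OCOCF3)2 (1.5 equiv), 45 °C; (iii) H2O/THF, rt
Reagents that add atoms: [bis(trifluoroacetoxy)iodo]benzene, O=C(OI(OC(=O)C(F)(F)F)c1ccccc1)C(F)(F)F (delivers the new ring oxygen as a trifluoroacetate)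
Why: Proposed new method: a one‑flask ketone‑directed ortho C–H oxygenation of an unprotected para‑hydroxyaryl ketone, in which TFAA first masks the phenol as aryl trifluoroacetate 9 to protect the ring from the iodine(III) oxidant, cationic Pd(II) in TFA then binds the acetyl oxygen and palladates the only free ortho C–H by concerted metalation–deprotonation to a five‑membered palladacycle, PhI(OCOCF3)2 oxidises it to Pd(IV), C–O reductive elimination gives bis(trifluoroacetate) 10, and water cleaves both esters at work‑up; the closest known reaction type is Pd(II)/Pd(IV) ortho‑hydroxylation of simple aryl ketones with PhI(OCOCF3)2 or K2S2O8 in TFA/TFAA, which to my knowledge has not been shown on free‑phenol substrates with in situ O‑trifluoroacetyl masking; no stereocentre is formed.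

**Compound list**
1 | 10‑bromodec‑1‑ene | C=CCCCCCCCCBr | starting material
2 | phenylmagnesium bromide | Br[Mg]c1ccccc1 | starting material
3 | dec‑9‑en‑1‑ylbenzene | C=CCCCCCCCCc1ccccc1 | intermediate
4 | 9‑borabicyclo[3.3.1]nonane (9‑BBN) | B1C2CCCC1CCC2 | starting material
5 | 1‑(2‑bromo‑4‑hydroxyphenyl)ethan‑1‑one | CC(=O)c1ccc(O)cc1Br | starting material
6 | 9‑(10‑phenyldecyl)‑9‑borabicyclo[3.3.1]nonane | c1ccccc1CCCCCCCCCCB1C2CCCC1CCC2 | intermediate
7 | 1‑[4‑hydroxy‑2‑(10‑phenyldecyl)phenyl]ethan‑1‑one | CC(=O)c1ccc(O)cc1CCCCCCCCCCc1ccccc1 | intermediate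
8 | trifluoroacetic anhydride | O=C(OC(=O)C(F)(F)F)C(F)(F)F | starting material
9 | 4‑acetyl‑3‑(10‑phenyldecyl)phenyl trifluoroacetate | CC(=O)c1ccc(OC(=O)C(F)(F)F)cc1CCCCCCCCCCc1ccccc1 | intermediate
10 | 4‑acetyl‑5‑(10‑phenyldecyl)‑1,3‑phenylene bis(trifluoroacetate) | CC(=O)c1c(OC(=O)C(F)(F)F)cc(OC(=O)C(F)(F)F)cc1CCCCCCCCCCc1ccccc1 | intermediate
11 | 1‑[2,4‑dihydroxy‑6‑(10‑phenyldecyl)phenyl]ethan‑1‑one | CC(=O)c1c(O)cc(O)cc1CCCCCCCCCCc1ccccc1 | target

**Total step count:** 3. **Longest linear sequence:** 3 (1 → 3 → 7 → 11).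

**Steps most likely to fail**

Step 3 (the proposed new step) is the most likely to fail. The palladacycle forces the acetyl methyl against the ortho CH2, which may slow C–H palladation. Iodine(III) could also oxidise the methyl ketone at its α‑carbon, and incomplete masking would expose the phenol to oxidation. The fallback uses known chemistry, sets out from 3 and comes back at 11. Alkene 3 is hydroborated with 4 to 6 as in step 2, and 6 is coupled with commercial 1‑bromo‑3,5‑dimethoxybenzene (PdCl2(dppf), aq K3PO4, THF, 60 °C) to give 1,3‑dimethoxy‑5‑(10‑phenyldecyl)benzene F1. Friedel–Crafts acetylation (AcCl, AlCl3, CH2Cl2, 0 °C) goes para to one methoxy group and ortho to the chain, giving 1‑[2,4‑dimethoxy‑6‑(10‑phenyldecyl)phenyl]ethan‑1‑one F2; the terminal phenyl ring is far less nucleophilic than the dimethoxyarene. BBr3 (CH2Cl2, −78 °C → rt) then cleaves both methyl ethers to give 11.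

Step 2 is next. The phenoxide‑bearing aryl–Pd species may transmetalate slowly, giving β‑hydride elimination or hydrodebromination, and aqueous base could cause aldol side reactions of the methyl ketone. The fallback sets out from 2 and comes back at 7. Grignard 2 is coupled with a threefold excess of 1,10‑dibromodecane (Li2CuCl4 cat., THF, 0 °C) to give (10‑bromodecyl)benzene F3. Zinc dust/LiCl in THF (50 °C) converts it into (10‑phenyldecyl)zinc bromide F4. A base‑free Negishi coupling of F4 (2 equiv, slow addition) with 5 under Pd(OAc)2/SPhos in THF at rt gives 7.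

Step 1 is the least risky. Biphenyl from Grignard homocoupling, or sluggish coupling of the aryl Grignard, would lower the yield. The fallback sets out from 1 and comes back at 3. Magnesium turnings in THF convert 1 into dec‑9‑en‑1‑ylmagnesium bromide F5, which is coupled with bromobenzene under NiCl2(dppp) (Kumada–Corriu, THF, rt → reflux) to give 3.

**Further compounds**
F1 | step 3 | 1,3‑dimethoxy‑5‑(10‑phenyldecyl)benzene | COc1cc(OC)cc(CCCCCCCCCCc2ccccc2)c1
F2 | step 3 | 1‑[2,4‑dimethoxy‑6‑(10‑phenyldecyl)phenyl]ethan‑1‑one | CC(=O)c1c(OC)cc(OC)cc1CCCCCCCCCCc1ccccc1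
F3 | step 2 | (10‑bromodecyl)benzene | BrCCCCCCCCCCc1ccccc1
F4 | step 2 | (10‑phenyldecyl)zinc bromide | Br[Zn]CCCCCCCCCCc1ccccc1
F5 | step 1 | dec‑9‑en‑1‑ylmagnesium bromide | C=CCCCCCCCC[Mg]Br
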